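**Retrosynthetic overview**
1. Numbering: ring A is the 5,6-dihydropyran-2-one and ring B the tetrahydropyran (O, C12–C16; C12 carries the chain, C16 the propenyl group). The chain runs from C1 (alkene CH on ring A) to C11 (carbinol on ring B).
2. Key disconnection C6–C7, both ends as nucleophiles: C6 as the primary pinacol boronate 11 (ring A masked as its methyl lactol acetal) and C7 as the dienyllithium from (Z)-iodide 28. They are joined oxidatively by I2/NaOMe (Zweifel olefination) with inversion, so the (Z)-iodide becomes the (7E)-alkene.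
3. Enabling feature: C7 is the fully substituted sp2 carbon of the C7=C8 alkene (it bears the methyl group), and C6 is a methylene whose only neighbouring stereocentre (C5) is β to boron. The ring A acetal and ring B tolerate alkyllithium and iodine, and a 1,2-shift from boron never makes C6 a radical or carbanion that the (3Z)-diene could trap at C2.
4. West (11): ring A by catalytic asymmetric hetero-Diels–Alder reaction, then C2–C3 by Negishi coupling with (Z)-iodide 4 made from a chiral-pool bromide. East (28): Evans aldol (C15, C16), vinylogous Mukaiyama aldol (C14), Sharpless epoxidation (C11, C12), two olefinations.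
5. Order of ring formation: ring A as acetal (step 4), ring B by 6-exo epoxide opening (step 15), ring A carbonyl restored after the coupling (steps 22 and 23).

Key step: step 21

Remarks on the chemistry (assumptions):
- The acetal centre of ring A is carried as the cis isomer from the cycloaddition; if it epimerises, both anomers converge at lactone 34.
- Silyl ketene acetal 19 is drawn as its (1Z) isomer; this geometry is lost in step 12.
- Lactol 33 (anomers) and iodoboronate 31 (two diastereomers at C7/C8) have these centres undefined in their SMILES; the centres disappear in the next event.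
- The antipode of the chromium catalyst in step 4 is assigned by analogy with its usual sense of induction for aliphatic aldehydes; the other antipode is equally available.

**Route**

Step 1
Reactants: 1 (S)-3-bromo-2-methylpropan-1-ol
Product: 2 (R)-2-methyl-3-(4,4,5,5-tetramethyl-1,3,2-dioxaborolan-2-yl)propan-1-ol
Conditions: B2pin2, CuI (copper iodide, 10 mol%), PPh3, LiOMe, DMF, 25 °C
Reagents that add atoms: bis(pinacolato)diboron, CC1(C)OB(OC1(C)C)B1OC(C)(C)C(C)(C)O1
Why: Copper-catalysed boryl substitution of a primary alkyl bromide; the future C5 stereocentre is β to the reacting carbon and untouched (S becomes R only because CH2B ranks below CH2OH), and boron goes in before any alkene is present.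

Step 2
Reactants: 2 (R)-2-methyl-3-(pinacolboryl)propan-1-ol
Product: 3 (R)-2-methyl-3-(4,4,5,5-tetramethyl-1,3,2-dioxaborolan-2-yl)propanal
Conditions: Dess–Martin periodinane, CH2Cl2, 0 °C to rt; crude used at once
Reagents that add atoms: none
Why: Dess–Martin oxidation is non-basic and leaves the C–B bond alone, so the α-stereocentre should survive; the β-boryl aldehyde is not chromatographed.

Step 3
Reactants: 3 (R)-2-methyl-3-(pinacolboryl)propanal
Product: 4 2-[(2R,3Z)-4-iodo-2-methylpent-3-en-1-yl]-4,4,5,5-tetramethyl-1,3,2-dioxaborolane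
Conditions: EtPPh3I, n-BuLi, THF, rt; I2, −78 °C; NaN(SiMe3)2, −20 °C; 3, −78 to −20 °C
Reagents that add atoms: ethyltriphenylphosphonium iodide, CC[P+](c1ccccc1)(c1ccccc1)c1ccccc1.[I-]; iodine, II
Why: Stork–Zhao-type Wittig olefination with the α-iodoethylidene ylide; kinetic oxaphosphetane formation places iodine cis to the C5 chain ((Z)-iodide), and the cold, short reaction should spare the α-stereocentre.

Step 4
Reactants: 5 (E)-1-methoxybuta-1,3-diene; 6 3-(triisopropylsilyl)prop-2-ynal
Product: 7 (2S,6R)-6-methoxy-2-[(triisopropylsilyl)ethynyl]-3,6-dihydro-2H-pyran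
Conditions: CrCl(L) (3 mol%, trivalent chromium; L = C27H29NO2, dianion of the Schiff base from (1S,2R)-1-aminoindan-2-ol and 3-(1-adamantyl)-2-hydroxy-5-methylbenzaldehyde), 4 Å molecular sieves, acetone, rt
Reagents that add atoms: none
Why: Catalytic asymmetric hetero-Diels–Alder reaction; the chiral chromium Lewis acid selects the aldehyde face (ring A carbinol centre, S) and the endo transition state gives the 2,6-cis acetal, ring A closing by a concerted [4+2] cycloaddition.

Step 5
Reactants: 7 silylalkyne acetal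
Product: 8 (2S,6R)-2-ethynyl-6-methoxy-3,6-dihydro-2H-pyran
Conditions: Bu4NF, THF, 0 °C
Reagents that add atoms: none
Why: Fluoride cleaves the C(sp)–Si bond, and the non-acidic medium leaves the acetal centre untouched.

Step 6
Reactants: 8 (2S,6R)-2-ethynyl-6-methoxy-3,6-dihydro-2H-pyran; 4 (Z)-iodide
Product: 11 2-[(2R,3Z,5E)-6-[(2S,6R)-6-methoxy-3,6-dihydro-2H-pyran-2-yl]-2,4-dimethylhexa-3,5-dien-1-yl]-4,4,5,5-tetramethyl-1,3,2-dioxaborolane, via alkenylzirconocene chloride 9 (not isolated), via alkenylzinc chloride 10 (not isolated)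
Conditions: Cp2Zr(H)Cl, THF, rt; ZnCl2, 0 °C; 4, Pd(PPh3)4 (5 mol%), rt
Reagents that add atoms: none
Why: syn-Hydrozirconation puts zirconium on the terminal carbon ((E)-alkenyl), and transmetalation to zinc and Negishi coupling proceed with retention at both sp2 carbons, so C2 ends cis to C5 ((1E,3Z)-diene); a primary alkyl–B(pin) does not transmetalate under these base-free conditions.

Step 7
Reactants: 12 (S)-4-benzyl-3-propanoyl-1,3-oxazolidin-2-one; 13 (E)-but-2-enal
Product: 14 (S)-4-benzyl-3-[(2S,3R,4E)-3-hydroxy-2-methylhex-4-enoyl]-1,3-oxazolidin-2-one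
Conditions: n-Bu2BOTf, Et3N, CH2Cl2, 0 °C; 13, −78 to 0 °C; aqueous phosphate buffer (pH 7), MeOH, H2O2
Reagents that add atoms: none
Why: Evans syn-aldol: the (Z)-boron enolate reacts through a chair Zimmerman–Traxler transition state with the benzyl group of the auxiliary shielding one enolate face, which sets C15 and C16 as the syn pair.

Step 8
Reactants: 14 aldol adduct
Product: 15 (2S,3R,4E)-3-hydroxy-N-methoxy-N,2-dimethylhex-4-enamide
Conditions: MeNH(OMe)·HCl, AlMe3, CH2Cl2, −20 to 0 °C
Reagents that add atoms: N,O-dimethylhydroxylamine hydrochloride, CNOC.Cl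
Why: Aluminium-amide transamination, assisted by the free β-hydroxyl, gives the Weinreb amide and releases the auxiliary without epimerisation at C15.

Step 9
Reactants: 15 Weinreb amide
Product: 16 (2S,3R,4E)-N-methoxy-N,2-dimethyl-3-(triethylsilyloxy)hex-4-enamide
Conditions: Et3SiCl, imidazole, DMF, 0 °C to rt
Reagents that add atoms: chlorotriethylsilane, CC[Si](Cl)(CC)CC
Why: Standard silylation; the triethylsilyl ether blocks the propenyl carbinol during the later epoxidation and is labile enough to come off with acid in step 15.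

Step 10
Reactants: 16 silylated Weinreb amide
Product: 17 (2S,3R,4E)-2-methyl-3-(triethylsilyloxy)hex-4-enal
Conditions: i-Bu2AlH, THF, −78 °C
Reagents that add atoms: none
Why: i-Bu2AlH adds once to the Weinreb amide and the chelated tetrahedral intermediate collapses to the aldehyde only on work-up, so over-reduction and α-epimerisation are not expected.

Step 11
Reactants: 18 methyl (E)-but-2-enoate
Product: 19 tert-butyl{[(1Z)-1-methoxybuta-1,3-dien-1-yl]oxy}dimethylsilane
Conditions: LiN(i-Pr)2, DMPU, THF, −78 °C; t-BuMe2SiCl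
Reagents that add atoms: tert-butylchlorodimethylsilane, CC(C)(C)[Si](C)(C)Cl
Why: γ-Deprotonation of the crotonate in the presence of DMPU gives the extended enolate, which is silylated on oxygen.

Step 12
Reactants: 17 aldehyde; 19 silyl ketene acetal
Product: 20 methyl (2E,5S,6R,7R,8E)-5-hydroxy-6-methyl-7-(triethylsilyloxy)deca-2,8-dienoate
Conditions: B(C6F5)3 (cat.), i-PrOH, Et2O, −78 °C
Reagents that add atoms: none
Why: Vinylogous Mukaiyama aldol reaction: the dienolate attacks through its γ-carbon and approaches the bulky borane–aldehyde complex in the Felkin–Anh sense (anti to C16, past the α-hydrogen), which should set C14 syn to the C15 methyl and complete the syn,syn triad, while i-PrOH takes up the silyl group.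

Step 13
Reactants: 20 hydroxy enoate
Product: 21 (2E,5S,6R,7R,8E)-6-methyl-7-(triethylsilyloxy)deca-2,8-diene-1,5-diol
Conditions: i-Bu2AlH, CH2Cl2, −78 °C
Reagents that add atoms: none
Why: i-Bu2AlH reduces the enoate 1,2 to the (E)-allylic alcohol; the free C14 hydroxyl is only deprotonated.

Step 14
Reactants: 21 allylic alcohol
Product: 22 (2S,3R,4R,5E)-1-[(2S,3S)-3-(hydroxymethyl)oxiran-2-yl]-3-methyl-4-(triethylsilyloxy)hept-5-en-2-ol
Conditions: Ti(Oi-Pr)4 (cat.), L-(+)-diisopropyl tartrate, t-BuOOH, 4 Å molecular sieves, CH2Cl2, −20 °C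
Reagents that add atoms: tert-butyl hydroperoxide, CC(C)(C)OO
Why: Sharpless asymmetric epoxidation: only the primary allylic alcohol binds titanium, and the L-(+)-tartrate catalyst delivers oxygen to the face that gives the (2S,3S)-epoxide (C11 and C12), while the silylated propenyl carbinol is not a substrate.

Step 15
Reactants: 22 epoxy alcohol
Product: 23 (S)-1-[(2R,4S,5R,6R)-4-hydroxy-5-methyl-6-[(E)-prop-1-en-1-yl]oxan-2-yl]ethane-1,2-diol
Conditions: camphorsulfonic acid (cat.), CH2Cl2/MeOH, 0 °C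
Reagents that add atoms: none
Why: Acidic methanolysis of the triethylsilyl ether frees O16, which opens the protonated epoxide at C12 in a 6-exo-tet mode with inversion (C12 becomes R) through a chair with the C12 and C16 substituents equatorial; this forms ring B and reveals the C11 hydroxyl with its configuration unchanged, the 5-endo attack of O14 and the 7-endo attack of O16 being disfavoured.

Step 16
Reactants: 23 triol
Product: 24 (2R,4S,5S,6R)-2-[(S)-1,2-bis(tert-butyldimethylsilyloxy)ethyl]-4-(tert-butyldimethylsilyloxy)-5-methyl-6-[(E)-prop-1-en-1-yl]oxane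
Conditions: t-BuMe2SiOTf, 2,6-lutidine, CH2Cl2, −78 to 0 °C
Reagents that add atoms: tert-butyldimethylsilyl trifluoromethanesulfonate, CC(C)(C)[Si](C)(C)OS(=O)(=O)C(F)(F)F
Why: The silyl triflate silylates all three hydroxyls, including the axial C14 hydroxyl next to the axial methyl group.

Step 17
Reactants: 24 tris-silyl ether
Product: 25 (S)-2-(tert-butyldimethylsilyloxy)-2-[(2R,4S,5S,6R)-4-(tert-butyldimethylsilyloxy)-5-methyl-6-[(E)-prop-1-en-1-yl]oxan-2-yl]ethan-1-ol
Conditions: HF·pyridine, pyridine, THF, 0 °C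
Reagents that add atoms: none
Why: Buffered HF·pyridine cleaves the unhindered primary silyl ether much faster than the two secondary ones.

Step 18
Reactants: 25 primary alcohol
Product: 26 (R)-2-(tert-butyldimethylsilyloxy)-2-[(2R,4S,5S,6R)-4-(tert-butyldimethylsilyloxy)-5-methyl-6-[(E)-prop-1-en-1-yl]oxan-2-yl]acetaldehyde
Conditions: Dess–Martin periodinane, CH2Cl2, 0 °C to rt
Reagents that add atoms: none
Why: Dess–Martin oxidation under non-basic conditions gives the α-silyloxy aldehyde without epimerising C11.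

Step 19
Reactants: 26 aldehyde
Product: 27 (2E,4S)-4-(tert-butyldimethylsilyloxy)-4-[(2R,4S,5S,6R)-4-(tert-butyldimethylsilyloxy)-5-methyl-6-[(E)-prop-1-en-1-yl]oxan-2-yl]but-2-enal
Conditions: Ph3P=CHCHO, toluene, 80 °C
Reagents that add atoms: (triphenylphosphoranylidene)acetaldehyde, O=CC=P(c1ccccc1)(c1ccccc1)c1ccccc1
Why: Wittig olefination with the stabilised formylmethylene ylide gives the (E)-enal (C9=C10); only a small excess of ylide is used to limit a second homologation.

Step 20
Reactants: 27 enal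
Product: 28 (2R,4S,5S,6R)-4-(tert-butyldimethylsilyloxy)-2-[(1S,2E,4Z)-1-(tert-butyldimethylsilyloxy)-5-iodohexa-2,4-dien-1-yl]-5-methyl-6-[(E)-prop-1-en-1-yl]oxane
Conditions: EtPPh3I, n-BuLi, THF, rt; I2, −78 °C; NaN(SiMe3)2, −20 °C; 27, −78 to −20 °C
Reagents that add atoms: ethyltriphenylphosphonium iodide, CC[P+](c1ccccc1)(c1ccccc1)c1ccccc1.[I-]; iodine, II
Why: Stork–Zhao-type Wittig olefination as in step 3 places iodine cis to C9, giving the (Z)-iodide that the invertive key step requires.

Step 21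
Reactants: 28 (Z)-dienyl iodide; 11 west boronate
Product: 32 (7E)-coupled polyene (11,14-bis-O-silyl ether of the target skeleton with ring A as its methyl lactol acetal), via dienyllithium 29 (not isolated), via lithium boronate 30 (not isolated), via β-iodoboronic ester 31 (not isolated)
Conditions: t-BuLi (2 equiv per 28), Et2O, −78 °C; 11, THF, −78 °C; I2, THF, −78 °C, dark; NaOMe, MeOH, −78 to 0 °C
Reagents that add atoms: none
Why: Zweifel olefination: iodine–lithium exchange turns 28 into the configurationally stable dienyllithium 29, which adds to boron of 11 to give boronate 30; I2 then attacks C8 while the C6–B bond migrates to C7 anti to the new C8–iodine bond (31), and NaOMe triggers anti elimination of boron and iodide. The closest known reaction type is the I2/NaOMe coupling of alkenyllithiums with primary and secondary alkyl pinacol boronates, a transition-metal-free union of two carbon nucleophiles. No ring is closed and no stereocentre is created; C5 is β to boron and untouched. The C7=C8 geometry is controlled by the anti-shift/anti-elimination sequence, which inverts the alkene: iodine (then boron) cis to C9 in 28 becomes C6 trans to C9, the (7E)-alkene. The step needs iodination at C8 of the boronate and not at C10 or at the neutral polyenes: the negative charge on boron makes C8 the most nucleophilic carbon, and −78 °C, darkness and prompt methoxide treatment should keep the isolated alkenes and the (3Z)-diene out of reach of iodine. Because C6 moves as a bonded electron pair, it never becomes a radical or free carbanion that the (3Z)-diene would trap at C2.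

Step 22
Reactants: 32 coupled acetal
Product: 33 lactol (ring A as 6-substituted 5,6-dihydro-2H-pyran-2-ol, anomeric mixture)
Conditions: pyridinium p-toluenesulfonate (cat.), acetone/H2O, rt
Reagents that add atoms: water, O
Why: Mild acid hydrolyses the allylic methyl acetal to the lactol while the silyl ethers are expected to stay on.

Step 23
Reactants: 33 lactol
Product: 34 bis-silyl lactone (11,14-bis-O-tert-butyldimethylsilyl ether of the target)
Conditions: MnO2, CH2Cl2, rt
Reagents that add atoms: none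
Why: MnO2 oxidises the allylic lactol to the α,β-unsaturated lactone; both carbinols are still silylated, so C11 and C14 cannot be oxidised.

Step 24
Reactants: 34 bis-silyl lactone
Product: 35 (6S)-6-[(1E,3Z,5R,7E,9E,11S)-11-hydroxy-11-[(2R,4S,5R,6R)-4-hydroxy-5-methyl-6-[(E)-prop-1-en-1-yl]oxan-2-yl]-3,5,7-trimethylundeca-1,3,7,9-tetraen-1-yl]-5,6-dihydro-2H-pyran-2-one (target)
Conditions: HF·pyridine, pyridine, THF, 0 °C to rt
Reagents that add atoms: none
Why: HF·pyridine removes both silyl ethers under conditions that should neither open the unsaturated lactone nor ionise the dienyl carbinol at C11.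

**Compound list**
1 | (S)-3-bromo-2-methylpropan-1-ol | BrC[C@@H](C)CO | starting material
2 | (R)-2-methyl-3-(4,4,5,5-tetramethyl-1,3,2-dioxaborolan-2-yl)propan-1-ol | CC1(C)OB(C[C@@H](C)CO)OC1(C)C | intermediate
3 | (R)-2-methyl-3-(4,4,5,5-tetramethyl-1,3,2-dioxaborolan-2-yl)propanal | CC1(C)OB(C[C@@H](C)C=O)OC1(C)C | intermediate
4 | 2-[(2R,3Z)-4-iodo-2-methylpent-3-en-1-yl]-4,4,5,5-tetramethyl-1,3,2-dioxaborolane | CC1(C)OB(C[C@@H](C)/C=C(/C)I)OC1(C)C | intermediate
5 | (E)-1-methoxybuta-1,3-diene | CO/C=C/C=C | starting material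
6 | 3-(triisopropylsilyl)prop-2-ynal | O=CC#C[Si](C(C)C)(C(C)C)C(C)C | starting material
7 | (2S,6R)-6-methoxy-2-[(triisopropylsilyl)ethynyl]-3,6-dihydro-2H-pyran | CO[C@H]1C=CC[C@@H](C#C[Si](C(C)C)(C(C)C)C(C)C)O1 | intermediate
8 | (2S,6R)-2-ethynyl-6-methoxy-3,6-dihydro-2H-pyran | CO[C@H]1C=CC[C@@H](C#C)O1 | intermediate
9 | chlorobis(cyclopentadienyl){(E)-2-[(2S,6R)-6-methoxy-3,6-dihydro-2H-pyran-2-yl]ethenyl}zirconium | CO[C@H]1C=CC[C@@H](/C=C/[Zr](Cl)(C2C=CC=C2)C2C=CC=C2)O1 | intermediate
10 | {(E)-2-[(2S,6R)-6-methoxy-3,6-dihydro-2H-pyran-2-yl]ethenyl}zinc chloride | CO[C@H]1C=CC[C@@H](/C=C/[Zn]Cl)O1 | intermediate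
11 | 2-[(2R,3Z,5E)-6-[(2S,6R)-6-methoxy-3,6-dihydro-2H-pyran-2-yl]-2,4-dimethylhexa-3,5-dien-1-yl]-4,4,5,5-tetramethyl-1,3,2-dioxaborolane | CC1(C)OB(C[C@@H](C)/C=C(C)\C=C\[C@@H]2CC=C[C@H](OC)O2)OC1(C)C | intermediate
12 | (S)-4-benzyl-3-propanoyl-1,3-oxazolidin-2-one | CCC(=O)N1[C@@H](Cc2ccccc2)COC1=O | starting material
13 | (E)-but-2-enal | C/C=C/C=O | starting material
14 | (S)-4-benzyl-3-[(2S,3R,4E)-3-hydroxy-2-methylhex-4-enoyl]-1,3-oxazolidin-2-one | C/C=C/[C@@H](O)[C@H](C)C(=O)N1[C@@H](Cc2ccccc2)COC1=O | intermediate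
15 | (2S,3R,4E)-3-hydroxy-N-methoxy-N,2-dimethylhex-4-enamide | C/C=C/[C@@H](O)[C@H](C)C(=O)N(C)OC | intermediate
16 | (2S,3R,4E)-N-methoxy-N,2-dimethyl-3-(triethylsilyloxy)hex-4-enamide | C/C=C/[C@@H](O[Si](CC)(CC)CC)[C@H](C)C(=O)N(C)OC | intermediate
17 | (2S,3R,4E)-2-methyl-3-(triethylsilyloxy)hex-4-enal | C/C=C/[C@@H](O[Si](CC)(CC)CC)[C@H](C)C=O | intermediate
18 | methyl (E)-but-2-enoate | C/C=C/C(=O)OC | starting material
19 | tert-butyl{[(1Z)-1-methoxybuta-1,3-dien-1-yl]oxy}dimethylsilane | C=C/C=C(/OC)O[Si](C)(C)C(C)(C)C | intermediate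
20 | methyl (2E,5S,6R,7R,8E)-5-hydroxy-6-methyl-7-(triethylsilyloxy)deca-2,8-dienoate | C/C=C/[C@@H](O[Si](CC)(CC)CC)[C@H](C)[C@@H](O)C/C=C/C(=O)OC | intermediate
21 | (2E,5S,6R,7R,8E)-6-methyl-7-(triethylsilyloxy)deca-2,8-diene-1,5-diol | C/C=C/[C@@H](O[Si](CC)(CC)CC)[C@H](C)[C@@H](O)C/C=C/CO | intermediate
22 | (2S,3R,4R,5E)-1-[(2S,3S)-3-(hydroxymethyl)oxiran-2-yl]-3-methyl-4-(triethylsilyloxy)hept-5-en-2-ol | C/C=C/[C@@H](O[Si](CC)(CC)CC)[C@H](C)[C@@H](O)C[C@@H]1O[C@H]1CO | intermediate
23 | (S)-1-[(2R,4S,5R,6R)-4-hydroxy-5-methyl-6-[(E)-prop-1-en-1-yl]oxan-2-yl]ethane-1,2-diol | C/C=C/[C@H]1O[C@@H]([C@@H](O)CO)C[C@H](O)[C@H]1C | intermediate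
24 | (2R,4S,5S,6R)-2-[(S)-1,2-bis(tert-butyldimethylsilyloxy)ethyl]-4-(tert-butyldimethylsilyloxy)-5-methyl-6-[(E)-prop-1-en-1-yl]oxane | C/C=C/[C@H]1O[C@@H]([C@@H](O[Si](C)(C)C(C)(C)C)CO[Si](C)(C)C(C)(C)C)C[C@H](O[Si](C)(C)C(C)(C)C)[C@H]1C | intermediate
25 | (S)-2-(tert-butyldimethylsilyloxy)-2-[(2R,4S,5S,6R)-4-(tert-butyldimethylsilyloxy)-5-methyl-6-[(E)-prop-1-en-1-yl]oxan-2-yl]ethan-1-ol | C/C=C/[C@H]1O[C@@H]([C@@H](O[Si](C)(C)C(C)(C)C)CO)C[C@H](O[Si](C)(C)C(C)(C)C)[C@H]1C | intermediate
26 | (R)-2-(tert-butyldimethylsilyloxy)-2-[(2R,4S,5S,6R)-4-(tert-butyldimethylsilyloxy)-5-methyl-6-[(E)-prop-1-en-1-yl]oxan-2-yl]acetaldehyde | C/C=C/[C@H]1O[C@@H]([C@@H](O[Si](C)(C)C(C)(C)C)C=O)C[C@H](O[Si](C)(C)C(C)(C)C)[C@H]1C | intermediate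
27 | (2E,4S)-4-(tert-butyldimethylsilyloxy)-4-[(2R,4S,5S,6R)-4-(tert-butyldimethylsilyloxy)-5-methyl-6-[(E)-prop-1-en-1-yl]oxan-2-yl]but-2-enal | C/C=C/[C@H]1O[C@@H]([C@@H](O[Si](C)(C)C(C)(C)C)/C=C/C=O)C[C@H](O[Si](C)(C)C(C)(C)C)[C@H]1C | intermediate
28 | (2R,4S,5S,6R)-4-(tert-butyldimethylsilyloxy)-2-[(1S,2E,4Z)-1-(tert-butyldimethylsilyloxy)-5-iodohexa-2,4-dien-1-yl]-5-methyl-6-[(E)-prop-1-en-1-yl]oxane | C/C=C/[C@H]1O[C@@H]([C@@H](O[Si](C)(C)C(C)(C)C)/C=C/C=C(/C)I)C[C@H](O[Si](C)(C)C(C)(C)C)[C@H]1C | intermediate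
29 | dienyllithium from 28 (lithium in place of iodine at C7, cis to C9) | C/C=C/[C@H]1O[C@@H]([C@@H](O[Si](C)(C)C(C)(C)C)/C=C/C=C(/C)[Li])C[C@H](O[Si](C)(C)C(C)(C)C)[C@H]1C | intermediate
30 | lithium boronate from 29 and 11 (boron bonded to C6, C7 and pinacolate) | [Li+].C/C=C/[C@H]1O[C@@H]([C@@H](O[Si](C)(C)C(C)(C)C)/C=C/C=C(/C)[B-]2(C[C@@H](C)/C=C(C)\C=C\[C@@H]3CC=C[C@H](OC)O3)OC(C)(C)C(C)(C)O2)C[C@H](O[Si](C)(C)C(C)(C)C)[C@H]1C | intermediate
31 | β-iodoboronic ester (C7 bears methyl, C6 and pinacolboryl; C8 bears iodine; C6 and iodine anti; two diastereomers) | C/C=C/[C@H]1O[C@@H]([C@@H](O[Si](C)(C)C(C)(C)C)/C=C/C(I)C(C)(C[C@@H](C)/C=C(C)\C=C\[C@@H]2CC=C[C@H](OC)O2)B2OC(C)(C)C(C)(C)O2)C[C@H](O[Si](C)(C)C(C)(C)C)[C@H]1C | intermediate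
32 | (7E)-coupled polyene: 11,14-bis-O-tert-butyldimethylsilyl ether of the target skeleton with ring A as its (2S,6R)-6-methoxy-3,6-dihydro-2H-pyran-2-yl acetal | C/C=C/[C@H]1O[C@@H]([C@@H](O[Si](C)(C)C(C)(C)C)/C=C/C=C(\C)C[C@@H](C)/C=C(C)\C=C\[C@@H]2CC=C[C@H](OC)O2)C[C@H](O[Si](C)(C)C(C)(C)C)[C@H]1C | intermediate
33 | lactol of 32 (ring A as 5,6-dihydro-2H-pyran-2-ol, anomeric mixture) | C/C=C/[C@H]1O[C@@H]([C@@H](O[Si](C)(C)C(C)(C)C)/C=C/C=C(\C)C[C@@H](C)/C=C(C)\C=C\[C@@H]2CC=CC(O)O2)C[C@H](O[Si](C)(C)C(C)(C)C)[C@H]1C | intermediate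
34 | 11,14-bis-O-tert-butyldimethylsilyl ether of the target | C/C=C/[C@H]1O[C@@H]([C@@H](O[Si](C)(C)C(C)(C)C)/C=C/C=C(\C)C[C@@H](C)/C=C(C)\C=C\[C@@H]2CC=CC(=O)O2)C[C@H](O[Si](C)(C)C(C)(C)C)[C@H]1C | intermediate
35 | (6S)-6-[(1E,3Z,5R,7E,9E,11S)-11-hydroxy-11-[(2R,4S,5R,6R)-4-hydroxy-5-methyl-6-[(E)-prop-1-en-1-yl]oxan-2-yl]-3,5,7-trimethylundeca-1,3,7,9-tetraen-1-yl]-5,6-dihydro-2H-pyran-2-one | C/C=C/[C@H]1O[C@@H]([C@@H](O)/C=C/C=C(\C)C[C@@H](C)/C=C(C)\C=C\[C@@H]2CC=CC(=O)O2)C[C@H](O)[C@H]1C | target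

**Step count**
Total: 24 steps. Longest linear sequence: 17 steps (12 to 35 through steps 7–10 and 12–24).

**Steps most likely to fail, with fallbacks**

Step 21 (key coupling). The risk is loss of geometric integrity: iodination at the remote diene terminus (C10) in place of C8, allylic migration of iodine in the iodoboronate before elimination, or iodine-mediated isomerisation of the (3Z)-diene. The fallback sets out from enal 27 and boronate 11 and comes back at 32. Ramirez olefination of 27 (CBr4, PPh3, CH2Cl2, 0 °C) should give the 1,1-dibromodiene F1. Suzuki–Miyaura coupling of 11 (PdCl2(dppf), Cs2CO3, THF/H2O) is expected to take place at the less hindered bromine trans to C9 and give the (Z)-bromodiene F2, with C6 already trans to C9. Negishi methylation with retention (Me2Zn, Pd(P(t-Bu)3)2, THF) then gives 32. C6 is transferred by two-electron transmetalation, and no iodine meets the polyene.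

Step 12 (vinylogous aldol). The risk is poor facial selectivity, because 1,2-induction (Felkin–Anh) and 1,3-induction from the β-silyloxy group pull in opposite senses for this syn aldehyde. The fallback sets out from the same reactants 17 and 19 and comes back at 20. If the 1,3-anti pathway wins, the main product is the (5R)-epimer F3. Mitsunobu inversion (4-nitrobenzoic acid, PPh3, diisopropyl azodicarboxylate, toluene, 0 °C) would give the (5S)-4-nitrobenzoate F4, and methanolysis (K2CO3, MeOH, 0 °C) gives 20. C14 is then set by SN2 inversion and not by facial selection.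

Step 20 (iodo-olefination of the enal). The risk is slow reaction of the conjugated aldehyde while the thermally labile iodo-ylide decomposes, with erosion of Z-selectivity. The fallback sets out from aldehyde 26 and comes back at 28, replacing steps 19 and 20. But-2-yn-1-ol is reduced with NaAlH2(OCH2CH2OMe)2 and the alkenylalane is quenched with I2 to give (Z)-3-iodobut-2-en-1-ol F5. Mitsunobu reaction with 1-phenyl-1H-tetrazole-5-thiol gives the sulfide F6, and oxidation ((NH4)6Mo7O24, H2O2, EtOH) gives the sulfone F7. Julia–Kocienski olefination of 26 with F7 (KN(SiMe3)2, DME, −78 °C) should form the (E)-C9=C10 bond and deliver 28 with the (Z)-iodoalkene already in place.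

Further compounds
F1 | step 21 | (2R,4S,5S,6R)-4-(tert-butyldimethylsilyloxy)-2-[(1S,2E)-5,5-dibromo-1-(tert-butyldimethylsilyloxy)penta-2,4-dien-1-yl]-5-methyl-6-[(E)-prop-1-en-1-yl]oxane | C/C=C/[C@H]1O[C@@H]([C@@H](O[Si](C)(C)C(C)(C)C)/C=C/C=C(Br)Br)C[C@H](O[Si](C)(C)C(C)(C)C)[C@H]1C
F2 | step 21 | (7Z)-7-bromo analogue of 32 (bromine in place of the C7 methyl group, cis to C9; C6 trans to C9) | C/C=C/[C@H]1O[C@@H]([C@@H](O[Si](C)(C)C(C)(C)C)/C=C/C=C(\Br)C[C@@H](C)/C=C(C)\C=C\[C@@H]2CC=C[C@H](OC)O2)C[C@H](O[Si](C)(C)C(C)(C)C)[C@H]1C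
F3 | step 12 | methyl (2E,5R,6R,7R,8E)-5-hydroxy-6-methyl-7-(triethylsilyloxy)deca-2,8-dienoate | C/C=C/[C@@H](O[Si](CC)(CC)CC)[C@H](C)[C@H](O)C/C=C/C(=O)OC
F4 | step 12 | methyl (2E,5S,6R,7R,8E)-6-methyl-5-(4-nitrobenzoyloxy)-7-(triethylsilyloxy)deca-2,8-dienoate | C/C=C/[C@@H](O[Si](CC)(CC)CC)[C@H](C)[C@@H](OC(=O)c1ccc(cc1)[N+](=O)[O-])C/C=C/C(=O)OC
F5 | step 20 | (Z)-3-iodobut-2-en-1-ol | C/C(I)=C/CO
F6 | step 20 | 5-{[(Z)-3-iodobut-2-en-1-yl]sulfanyl}-1-phenyl-1H-tetrazole | C/C(I)=C/CSc1nnnn1-c1ccccc1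
F7 | step 20 | 5-{[(Z)-3-iodobut-2-en-1-yl]sulfonyl}-1-phenyl-1H-tetrazole | C/C(I)=C/CS(=O)(=O)c1nnnn1-c1ccccc1
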